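An equivalent was the unit I reckoned in, and 1 equiv of partner was the zero of my scale: there the two charges match one for one.

substrate 0.31 M; partner 0.600 equiv; time 15 d

    substrate + partner + released group → product + 2 released group (k1 = 0.072 M⁻² s⁻¹)
    substrate + partner → product + released group (k2 = 1.0 × 10⁻⁴ M⁻¹ s⁻¹)

1. the product standing at 15 d, as a percentage of the substrate charged
2. amount of product if the flask were left three thousand times as long, in percent of the substrate charged

Each arrow consumes one substrate and one partner, so the bench rule was that the yield equals what the limiting reagent allows. I called this the ceiling c: the lesser of the two charges, as a fraction of the substrate charged, here 60.0 %. The partner stood at 0.186 M, less than the 0.31 M of substrate, so this flask lay below the zero.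

The rule has two borders. Where the ratio of partner to substrate passes 1, the ceiling belongs to the substrate. The rule also ignores time, so I held the time against the partner's lifetime. By the second step alone, with the substrate taken as already down to what the ceiling leaves, I reckoned the partner's half-life at 0.647 d. The 15 d of this flask spans 23.2 such half-lives, and the first step adds to that rate. I therefore committed to 60.0 % for the product at the asked time and 60.0 % for the long wait.

The forecast gave 60 % (range 59.5 % to 60 %) and 60 % (range 59.5 % to 60 %), holding that “product stops at 60% of the substrate charged and waiting longer adds nothing”.

The simulation gave 60.0 % for the product at 15 d and 60.0 % for the long wait. In this flask the midpoint of the conversion reached at the asked time came at 0.358 h, and the 15 d allowed was 1006 times as long. By 1.50 d the product already stood at 60.0 %, with the partner at 0 % of its charge, and 40 % of the substrate stayed unused to the end. The same flask charged with 0.360 equiv of partner has a ceiling of 36.0 %, and its product stood at 36.0 % at 15.0 d, with 64 % of the substrate left.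

The constants used here come from no measurement; what happens was integrated by code.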